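**Retrosynthetic overview**

1. The target is a catechol arene (ring A) fused to a 1,2-dihydronaphthalene carbocycle (ring B) that carries a 2-pyranone (ring C) on C1. The last step is a global acidolysis of two tert-butyl esters and one MOM ether; the methyl ester is already in place.
2. Ring B is the only ring built on the main line and is closed last, by forming the C1–C2 bond in one isothiourea-catalysed cascade: quinone methide formation, enantioselective 1,6-addition of a catalyst-bound ester dienolate, methanolysis.
3. Enabling feature: the C6 hydroxyl of ring A is para to C8a, so benzylic C1 (bonded to C8a and to C3' of ring C) can be unveiled as the exocyclic carbon of a para-quinone methide (transient dearomatisation of ring A). C2 is alpha to the future ester carbonyl and allylic to C3=C4, so it enolises as an acyl ammonium; rearomatisation drives the closure.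
4. The acyclic precursor comes from a Mizoroki–Heck arylation of an itaconate half-ester (C4a–C4 bond; supplies C2, C3, C4 and both carboxyls, already differentiated) and a Nozaki–Hiyama–Kishi addition of a pyranone 3-triflate to the aryl aldehyde (C1–C3' bond).
5. Building blocks: 2-bromo-4,5-dihydroxybenzaldehyde (ring A), monomethyl itaconate, galactaric acid (ring C).

Key step: step 12

Remark on numbering: ring B is numbered as 1,2-dihydronaphthalene (C1 pyranone-bearing, C2 CO2Me, C3 CO2H, C4 =CH, C4a/C8a fusion, C6 para to C8a); pyranone atoms are primed.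
Remark on stereochemistry: compounds 14, 15 and 16 are racemic at C1; this centre is erased in step 12.

**Route**

Step 1
Reactants: 1 galactaric acid
Product: 3 3-hydroxy-2-oxo-2H-pyran-6-carboxylic acid, via acetoxypyranone acid 2 (not isolated)
Conditions: Ac2O, pyridine, 90 °C; then 3 M aq. HCl, 60 °C
Reagents that add atoms: none
Why: Known dehydrative cyclisation of an aldaric acid: peracetylation, two eliminations of acetic acid and delta-lactonisation of the C5 oxygen onto C1 give the 3-acetoxy-2-pyranone, whose enol acetate is then cleaved by aqueous acid; no stereocentre remains.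

Step 2
Reactants: 3 3-hydroxy-2-oxo-2H-pyran-6-carboxylic acid
Product: 4 tert-butyl 3-hydroxy-2-oxo-2H-pyran-6-carboxylate
Conditions: tert-butyl 2,2,2-trichloroacetimidate (2 equiv), THF/cyclohexane, rt
Reagents that add atoms: tert-butyl 2,2,2-trichloroacetimidate, CC(C)(C)OC(=N)C(Cl)(Cl)Cl
Why: Imidate tert-butylation is selective for the strongly acidic carboxyl group, which protonates the imidate itself, while the enolic 3-OH is left free without a Lewis acid.

Step 3
Reactants: 4 tert-butyl 3-hydroxy-2-oxo-2H-pyran-6-carboxylate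
Product: 5 tert-butyl 2-oxo-3-(trifluoromethanesulfonyloxy)-2H-pyran-6-carboxylate
Conditions: Tf2O (1.1 equiv), pyridine (1.5 equiv), CH2Cl2, −78 to 0 °C
Reagents that add atoms: trifluoromethanesulfonic anhydride, O=S(=O)(OS(=O)(=O)C(F)(F)F)C(F)(F)F
Why: Standard O-triflation of an acidic enol hydroxyl gives an alkenyl triflate fit for oxidative addition.

Step 4
Reactants: 6 4-methyl hydrogen itaconate (monomethyl itaconate)
Product: 7 1-tert-butyl 4-methyl 2-methylidenebutanedioate
Conditions: tert-butyl 2,2,2-trichloroacetimidate (2 equiv), BF3·OEt2 (5 mol%), CH2Cl2/cyclohexane, rt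
Reagents that add atoms: tert-butyl 2,2,2-trichloroacetimidate, CC(C)(C)OC(=N)C(Cl)(Cl)Cl
Why: Lewis-acid-catalysed imidate tert-butylation of the conjugated carboxyl under non-basic conditions avoids isomerisation of the itaconate double bond.

Step 5
Reactants: 7 1-tert-butyl 4-methyl 2-methylidenebutanedioate
Product: 8 3-(tert-butoxycarbonyl)but-3-enoic acid
Conditions: LiOH·H2O (1.05 equiv), THF/H2O (3:1), 0 °C; then 1 M HCl
Reagents that add atoms: lithium hydroxide, [Li+].[OH-]
Why: Chemoselective saponification, because the unhindered non-conjugated methyl ester hydrolyses much faster than the hindered conjugated tert-butyl ester.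

Step 6
Reactants: 9 2-bromo-4,5-dihydroxybenzaldehyde
Product: 10 2-bromo-4-hydroxy-5-(methoxymethoxy)benzaldehyde
Conditions: NaH (2.2 equiv), DMSO, rt; then MOMCl (1.0 equiv), 0 °C to rt
Reagents that add atoms: chloromethyl methyl ether, COCCl
Why: Regioselective mono-O-alkylation of a catechol dianion: the phenoxide meta to the formyl group is not delocalised into the aldehyde, so it is the more nucleophilic and takes the single equivalent of electrophile.

Step 7
Reactants: 10 2-bromo-4-hydroxy-5-(methoxymethoxy)benzaldehyde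
Product: 11 2-bromo-4-(tert-butyldimethylsilyloxy)-5-(methoxymethoxy)benzaldehyde
Conditions: TBSCl (1.2 equiv), imidazole (2.5 equiv), CH2Cl2, rt
Reagents that add atoms: tert-butyldimethylsilyl chloride, CC(C)(C)[Si](C)(C)Cl
Why: Standard silylation masks the phenol that will later trigger quinone methide formation.

Step 8
Reactants: 11 2-bromo-4-(tert-butyldimethylsilyloxy)-5-(methoxymethoxy)benzaldehyde; 8 3-(tert-butoxycarbonyl)but-3-enoic acid
Product: 12 (E)-3-(tert-butoxycarbonyl)-4-[5-(tert-butyldimethylsilyloxy)-2-formyl-4-(methoxymethoxy)phenyl]but-3-enoic acid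
Conditions: Pd(OAc)2 (5 mol%), P(o-tol)3 (12 mol%), Et3N (3 equiv), MeCN, 80 °C
Reagents that add atoms: none
Why: Mizoroki–Heck arylation of a 1,1-disubstituted alkene: zerovalent palladium inserts into the C–Br bond, syn-carbopalladation occurs at the CH2 terminus and syn beta-hydride elimination of the benzylic hydrogen should give the conjugated (E)-arylidene succinate (aryl anti to the bulkier tert-butoxycarbonyl group).

Step 9
Reactants: 12 (E)-3-(tert-butoxycarbonyl)-4-[5-(tert-butyldimethylsilyloxy)-2-formyl-4-(methoxymethoxy)phenyl]but-3-enoic acid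
Product: 13 1-tert-butyl 4-(2,4,6-trichlorophenyl) (E)-2-[5-(tert-butyldimethylsilyloxy)-2-formyl-4-(methoxymethoxy)benzylidene]butanedioate
Conditions: 2,4,6-trichlorophenol (1.2 equiv), DCC (1.1 equiv), EtOAc, 0 °C to rt
Reagents that add atoms: 2,4,6-trichlorophenol, Oc1c(Cl)cc(Cl)cc1Cl
Why: Carbodiimide active-ester formation runs without base, so the acidic CH2 beside the new aryl ester cannot condense with the neighbouring aldehyde.

Step 10
Reactants: 13 1-tert-butyl 4-(2,4,6-trichlorophenyl) (E)-2-[5-(tert-butyldimethylsilyloxy)-2-formyl-4-(methoxymethoxy)benzylidene]butanedioate; 5 tert-butyl 2-oxo-3-(trifluoromethanesulfonyloxy)-2H-pyran-6-carboxylate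
Product: 14 1-tert-butyl 4-(2,4,6-trichlorophenyl) (E)-2-{2-[(6-tert-butoxycarbonyl-2-oxo-2H-pyran-3-yl)(hydroxy)methyl]-5-(tert-butyldimethylsilyloxy)-4-(methoxymethoxy)benzylidene}butanedioate (racemic carbinol)
Conditions: CrCl2 (4 equiv), NiCl2 (2 mol%), degassed DMF, rt
Reagents that add atoms: none
Why: Nozaki–Hiyama–Kishi coupling: zerovalent nickel inserts into the alkenyl C–OTf bond and transmetalation gives an alkenyl species of trivalent chromium that adds to the aldehyde in the presence of esters, the lactone and the aryl ester; the carbinol centre forms as a racemate, which does not matter because step 12 erases it.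

Step 11
Reactants: 14 racemic carbinol
Product: 16 1-tert-butyl 4-(2,4,6-trichlorophenyl) (E)-2-{2-[(6-tert-butoxycarbonyl-2-oxo-2H-pyran-3-yl)(4-methylbenzenesulfonyl)methyl]-5-hydroxy-4-(methoxymethoxy)benzylidene}butanedioate (racemic sulfone), via phenol carbinol 15 (not isolated)
Conditions: HF·pyridine, THF, 0 °C; then TolSO2H (2 equiv), rt
Reagents that add atoms: 4-methylbenzenesulfinic acid, Cc1ccc(cc1)S(=O)O
Why: Fluoride cleaves the aryl silyl ether, and the resulting para-hydroxybenzyl alcohol ionises under the mildly acidic conditions to a quinone methide that is captured at C1 by the S-nucleophilic sulfinic acid (1,6-addition), giving a storable quinone methide precursor.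

Step 12
Reactants: 16 racemic sulfone
Product: 19 3-tert-butyl 2-methyl (1R,2R)-1-(6-tert-butoxycarbonyl-2-oxo-2H-pyran-3-yl)-6-hydroxy-7-(methoxymethoxy)-1,2-dihydronaphthalene-2,3-dicarboxylate, via quinone methide 17 (not isolated), via cyclised trichlorophenyl ester 18 (not isolated)
Conditions: (2S,3R)-HyperBTM (20 mol%), iPr2NEt (2.5 equiv), CH2Cl2 (0.01 M), argon, −20 °C to rt; then MeOH (20 equiv), DMAP (20 mol%), rt
Reagents that add atoms: methanol, CO
Why: Proposed new method: iPr2NEt deprotonates the C6 phenol and expels sulfinate to give para-quinone methide 17, while HyperBTM is N-acylated by the trichlorophenyl ester and the released aryloxide removes a C2 proton to give a (Z)-ammonium dienolate whose oxygen is held syn to the catalyst sulfur; C2 then adds to the exocyclic C1 of 17 (1,6-addition with rearomatisation of ring A), aryloxide rebound releases the catalyst as ester 18, and the MeOH/DMAP quench gives methyl ester 19. The closest known reactions are the isothiourea-catalysed intermolecular 1,6-addition of aryl-ester-derived ammonium enolates to preformed para-quinone methides and isothiourea-catalysed intramolecular Michael cyclisations; new here are the quinone methide made in the flask, the beta,gamma-unsaturated donor and the ring closure. Ring B closes in a 6-(enolexo)-endo-trig mode through a half-chair in which the hydrogens on C1 and C2 point inward, so the pyranone and the acyl group should end up trans. C2 is set by the catalyst, whose C2 phenyl group shields one enolate face (attack anti to phenyl, predicted R with the (2S,3R) catalyst), and C1 follows from C2 through the tether (predicted R); the racemic centre of 16 is erased in 17, so the step is enantioconvergent. The step needs alpha- over gamma-reactivity of the dienolate (gamma-attack on C1 would give a four-membered ring, and the E-alkene holds C2 next to C1), intra- over intermolecular capture of 17 (high dilution), and no background enolisation (iPr2NEt does not enolise the aryl ester without the Lewis base).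

Step 13
Reactants: 19 protected (1R,2R)-dihydronaphthalene
Product: 20 (1R,2R)-1-(6-carboxy-2-oxo-2H-pyran-3-yl)-6,7-dihydroxy-2-(methoxycarbonyl)-1,2-dihydronaphthalene-3-carboxylic acid (CNP0239263.1)
Conditions: TFA/CH2Cl2 (1:1), H2O (5 equiv), anisole (5 equiv), argon, 0 °C to rt
Reagents that add atoms: none
Why: Acidolysis fragments both tert-butyl esters (loss of 2-methylpropene) and hydrolyses the MOM acetal, while the methyl ester, the enol lactone and the two stereocentres are not acid-labile.

**Compound list**

1 | galactaric acid | OC(=O)[C@H](O)[C@@H](O)[C@@H](O)[C@H](O)C(=O)O | starting material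
2 | 3-acetoxy-2-oxo-2H-pyran-6-carboxylic acid | CC(=O)Oc1ccc(C(=O)O)oc1=O | intermediate
3 | 3-hydroxy-2-oxo-2H-pyran-6-carboxylic acid | O=C(O)c1ccc(O)c(=O)o1 | intermediate
4 | tert-butyl 3-hydroxy-2-oxo-2H-pyran-6-carboxylate | CC(C)(C)OC(=O)c1ccc(O)c(=O)o1 | intermediate
5 | tert-butyl 2-oxo-3-(trifluoromethanesulfonyloxy)-2H-pyran-6-carboxylate | CC(C)(C)OC(=O)c1ccc(OS(=O)(=O)C(F)(F)F)c(=O)o1 | intermediate
6 | 4-methyl hydrogen itaconate | C=C(CC(=O)OC)C(=O)O | starting material
7 | 1-tert-butyl 4-methyl 2-methylidenebutanedioate | C=C(CC(=O)OC)C(=O)OC(C)(C)C | intermediate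
8 | 3-(tert-butoxycarbonyl)but-3-enoic acid | C=C(CC(=O)O)C(=O)OC(C)(C)C | intermediate
9 | 2-bromo-4,5-dihydroxybenzaldehyde | O=Cc1cc(O)c(O)cc1Br | starting material
10 | 2-bromo-4-hydroxy-5-(methoxymethoxy)benzaldehyde | O=Cc1cc(OCOC)c(O)cc1Br | intermediate
11 | 2-bromo-4-(tert-butyldimethylsilyloxy)-5-(methoxymethoxy)benzaldehyde | O=Cc1cc(OCOC)c(O[Si](C)(C)C(C)(C)C)cc1Br | intermediate
12 | (E)-arylidene succinate half-ester (free acid at C2 carboxyl) | O=Cc1cc(OCOC)c(O[Si](C)(C)C(C)(C)C)cc1/C=C(\CC(=O)O)C(=O)OC(C)(C)C | intermediate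
13 | (E)-arylidene succinate, 2,4,6-trichlorophenyl/tert-butyl diester, aldehyde | O=Cc1cc(OCOC)c(O[Si](C)(C)C(C)(C)C)cc1/C=C(\CC(=O)Oc1c(Cl)cc(Cl)cc1Cl)C(=O)OC(C)(C)C | intermediate
14 | racemic carbinol (silyl ether) | OC(c1cc(OCOC)c(O[Si](C)(C)C(C)(C)C)cc1/C=C(\CC(=O)Oc1c(Cl)cc(Cl)cc1Cl)C(=O)OC(C)(C)C)c1ccc(C(=O)OC(C)(C)C)oc1=O | intermediate
15 | racemic carbinol (free phenol) | OC(c1cc(OCOC)c(O)cc1/C=C(\CC(=O)Oc1c(Cl)cc(Cl)cc1Cl)C(=O)OC(C)(C)C)c1ccc(C(=O)OC(C)(C)C)oc1=O | intermediate
16 | racemic sulfone (quinone methide precursor) | Cc1ccc(cc1)S(=O)(=O)C(c1cc(OCOC)c(O)cc1/C=C(\CC(=O)Oc1c(Cl)cc(Cl)cc1Cl)C(=O)OC(C)(C)C)c1ccc(C(=O)OC(C)(C)C)oc1=O | intermediate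
17 | para-quinone methide | O=C1C=C(/C=C(\CC(=O)Oc2c(Cl)cc(Cl)cc2Cl)C(=O)OC(C)(C)C)C(=Cc2ccc(C(=O)OC(C)(C)C)oc2=O)C=C1OCOC | intermediate
18 | (1R,2R) cyclised 2,4,6-trichlorophenyl ester | Clc1cc(Cl)cc(Cl)c1OC(=O)[C@H]1C(C(=O)OC(C)(C)C)=Cc2cc(O)c(OCOC)cc2[C@@H]1c1ccc(C(=O)OC(C)(C)C)oc1=O | intermediate
19 | (1R,2R) methyl ester, protected | COC(=O)[C@H]1C(C(=O)OC(C)(C)C)=Cc2cc(O)c(OCOC)cc2[C@@H]1c1ccc(C(=O)OC(C)(C)C)oc1=O | intermediate
20 | CNP0239263.1 | COC(=O)[C@H]1C(C(=O)O)=Cc2cc(O)c(O)cc2[C@@H]1c1ccc(C(=O)O)oc1=O | target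

**Totals and risks**

Total step count: 13. Longest linear sequence: 8 steps (steps 6 to 13 from compound 9; equally steps 4, 5 and 8 to 13 from compound 6).

Risk 1, step 12 (proposed new method). What may go wrong:
- insufficient facial control in the ring closure (low enantiomer ratio or a cis/trans mixture);
- stalling of catalyst turnover by acyl transfer to the product phenoxide;
- intermolecular capture of the quinone methide (oligomers).

If only the sense of induction is opposite to the model, the (2R,3S) catalyst is used instead. Fallback with known chemistry, from 16 back to 19: sulfone 16 is treated with an achiral base (DBU, THF, 0 °C), which forms quinone methide 17 and the ester dienolate. Base-mediated intramolecular 1,6-addition under equilibrating conditions should give the racemic trans trichlorophenyl ester F1. Methanolysis (MeOH, DMAP) then gives the racemic trans methyl ester F2, which is resolved by preparative chiral-phase SFC to return 19.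

Risk 2, step 10. What may go wrong:
- slow oxidative addition, reductive homocoupling or hydrodetriflation of the electron-poor triflate;
- premature condensation of the acidic CH2 of the aryl ester with the neighbouring aldehyde under the Lewis-acidic chromium salts.

Fallback, from 5 back to 14: Miyaura borylation of triflate 5 (B2pin2, PdCl2(dppf), KOAc, dioxane, 80 °C) should give tert-butyl 2-oxo-3-(4,4,5,5-tetramethyl-1,3,2-dioxaborolan-2-yl)-2H-pyran-6-carboxylate F3. This is added to aldehyde 13 by the known rhodium-catalysed 1,2-addition of alkenylboron reagents to aldehydes ([Rh(cod)OH]2, dioxane/H2O 10:1, 50 °C), returning carbinol 14.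

Risk 3, step 8. What may go wrong:
- beta-hydride elimination towards the CH2CO2H side (benzyl-fumarate regioisomer);
- double-bond migration or E/Z scrambling.

Fallback, from 11 back to 12:
- The formyl group of 11 is masked with ethylene glycol (PPTS, benzene, reflux) as 2-[2-bromo-4-(tert-butyldimethylsilyloxy)-5-(methoxymethoxy)phenyl]-1,3-dioxolane F4.
- Bromine–lithium exchange (n-BuLi, THF, −78 °C) and a DMF quench give 5-(tert-butyldimethylsilyloxy)-2-(1,3-dioxolan-2-yl)-4-(methoxymethoxy)benzaldehyde F5.
- Wittig olefination (toluene, 80 °C) with the stabilised ylide tert-butyl hydrogen 2-(triphenylphosphoranylidene)succinate F6, made from commercial (triphenylphosphoranylidene)succinic anhydride and tert-butanol, gives the (E)-arylidene half-ester acetal F7.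
- Mild acetal hydrolysis (PPTS, acetone/H2O, 40 °C) returns acid 12.

Further compounds
F1 | step 12 | racemic trans cyclised 2,4,6-trichlorophenyl ester | Clc1cc(Cl)cc(Cl)c1OC(=O)[C@H]1C(C(=O)OC(C)(C)C)=Cc2cc(O)c(OCOC)cc2[C@@H]1c1ccc(C(=O)OC(C)(C)C)oc1=O.Clc1cc(Cl)cc(Cl)c1OC(=O)[C@@H]1C(C(=O)OC(C)(C)C)=Cc2cc(O)c(OCOC)cc2[C@H]1c1ccc(C(=O)OC(C)(C)C)oc1=O
F2 | step 12 | racemic trans methyl ester | COC(=O)[C@H]1C(C(=O)OC(C)(C)C)=Cc2cc(O)c(OCOC)cc2[C@@H]1c1ccc(C(=O)OC(C)(C)C)oc1=O.COC(=O)[C@@H]1C(C(=O)OC(C)(C)C)=Cc2cc(O)c(OCOC)cc2[C@H]1c1ccc(C(=O)OC(C)(C)C)oc1=O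
F3 | step 10 | tert-butyl 2-oxo-3-(4,4,5,5-tetramethyl-1,3,2-dioxaborolan-2-yl)-2H-pyran-6-carboxylate | CC(C)(C)OC(=O)c1ccc(B2OC(C)(C)C(C)(C)O2)c(=O)o1
F4 | step 8 | 2-[2-bromo-4-(tert-butyldimethylsilyloxy)-5-(methoxymethoxy)phenyl]-1,3-dioxolane | O1CCOC1c1cc(OCOC)c(O[Si](C)(C)C(C)(C)C)cc1Br
F5 | step 8 | 5-(tert-butyldimethylsilyloxy)-2-(1,3-dioxolan-2-yl)-4-(methoxymethoxy)benzaldehyde | O1CCOC1c1cc(OCOC)c(O[Si](C)(C)C(C)(C)C)cc1C=O
F6 | step 8 | tert-butyl hydrogen 2-(triphenylphosphoranylidene)succinate | CC(C)(C)OC(=O)C(CC(=O)O)=P(c1ccccc1)(c1ccccc1)c1ccccc1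
F7 | step 8 | (E)-3-(tert-butoxycarbonyl)-4-[5-(tert-butyldimethylsilyloxy)-2-(1,3-dioxolan-2-yl)-4-(methoxymethoxy)phenyl]but-3-enoic acid | O1CCOC1c1cc(OCOC)c(O[Si](C)(C)C(C)(C)C)cc1/C=C(\CC(=O)O)C(=O)OC(C)(C)C
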